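Read these runs by the Q still left, not by the X made, and a chain length takes one division.

all flasks: Z 22 mM

| charge | Q | remark | time |
|---|---|---|---|
| birch | 0.44 M (fed, over 2.5 h) | run made earlier; the fed solution adds 0.10 times the starting volume |  |
| oak | 0.78 M (fed, over 2.5 h) | run made earlier; the fed solution adds 0.10 times the starting volume |  |
| Monday's | 0.50 M (fed, over 2.5 h) | the fed solution adds 0.10 times the starting volume | 4.0 d |
| Wednesday's | 0.30 M (fed, over 2.5 h) | the fed solution adds 0.10 times the starting volume | 4.0 d |

- which of the two ends with the longer chains by the average number of monomer units in a chain (chains begun, living or dead) ("neither" if they lie within 10%) (Monday's / Wednesday's / neither)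
- average number of monomer units in a chain (chains begun, living or dead) at the end, Monday's
- average number of monomer units in a chain (chains begun, living or dead) at the end, Wednesday's

- birch (time / d: X / %): 0.333: 27.5; 1.04: 36.8; 1.67: 41.0; 3.00: 46.7; 4.00: 47.4
- oak (time / d: X / %): 0.333: 25.6; 1.04: 35.0; 1.67: 41.2; 3.00: 43.1; 4.00: 48.1

(readings scatter by 1 percentage point)

- charges are per starting volume, the dose included; the dosed solution carries all of it
- the average divides the monomer in chains by the number of chains begun, living and dead together
- the earlier runs do not show the number of chains; that part of a forecast is a guess

I turned the two columns of X into the fraction of Q left. At 0.333 d birch had 72.5% left and oak 74.4%, a gap of 1.9 percentage points against a scatter of 1 point. At 4.00 d birch had 52.6% and oak 51.9%, a gap of 0.7 points. Yet oak was charged 1.77 times the [Q] of birch, so I took the fraction left at that time as the same for both new flasks, at the mean of 52.2%. For Wednesday's this was an extrapolation, since its 0.30 M is less than birch's 0.44 M.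

The runs did not show the chains, so I guessed one chain for each Z charged. I multiplied the charged [Q] by one minus the fraction left and divided by the charged [Z]. That gave 10.9 on Monday's and 6.51 on Wednesday's. This quantity, the Q reacted over the Z charged, I called the units per starter. By it Monday's came out 1.67 times Wednesday's, outside the margin of 10%.

The forecast chose Monday's, with 13 and 8. These are higher than my figures, because it took up the case that “only about 80% of Z starts chains”.

The flask gave Monday's, with 10.8 on Monday's and 6.53 on Wednesday's, against units per starter of 10.9 and 6.51.

    Q + Z → J + X (k = 6.60 M⁻¹ h⁻¹)
    Q + J → X + J, rate k2*[J]*[Q] (k = 6.20 M⁻¹ h⁻¹)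
    X + J → Q + J, rate k3*[J] as long as [X] is above zero (k = 0.190 h⁻¹)
    2 J → L (k = 20.0 M⁻¹ h⁻¹)

On Wednesday's at 0.348 d, the half-life of Z by its conversion with Q was 0.53 h, far shorter than the 1.4 d half-life of Q by the making of X. At 4.00 d Wednesday's held 0% of its Z, the limiting reagent, beside 52% of its Q.

Then I took Wednesday's flask read at 40 h. The birch and oak runs at 1.67 d showed X of 41.0% and 41.2%, so I scaled Wednesday's units per starter by the mean of these over the mean fraction taken at 4.00 d, which gave 5.60, and the flask computed to 5.70.

The data were generated by integration from invented constants; the scatter is artificial.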